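**Retrosynthetic overview**

- The route rests on the trisubstituted C2=C3 alkene of the central 2-(oxymethyl)but-2-enoate, whose C3 methyl lies cis to the C1 ester carbonyl (the less stable geometry). It is cut by a Z-selective Horner–Wadsworth–Emmons olefination of acetaldehyde with an α-substituted diphenyl phosphonate that already carries the (S)-benzylic ester.
- The angelate C–O bond is disconnected last: the primary allylic alcohol freed from its 4-methoxybenzyl ether is acylated with angelic acid under non-isomerising conditions.
- The phosphonate comes from C-alkylation of a diphenyl phosphonoacetate with 4-methoxybenzyl chloromethyl ether; the phosphonoacetate comes from the bromoacetate and diphenyl phosphite.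
- The only stereocentre (benzylic, S) is set first by catalytic asymmetric ethylation of 3,4,5-trimethoxybenzaldehyde.
- No ring is formed: the only ring, the 3,4,5-trimethoxybenzene ring, is bought.

Key step: step 7

Assumption: 4-methoxybenzyl chloromethyl ether is too labile to buy and store, so it is made fresh (steps 4 and 5) and used crude.

**Route**

Step 1
Reactants: 1 3,4,5-trimethoxybenzaldehyde
Product: 2 (S)-1-(3,4,5-trimethoxyphenyl)propan-1-ol
Conditions: Et2Zn (2 equiv, hexanes), (2S)-(−)-3-exo-(dimethylamino)isoborneol (5 mol %), toluene, 0 °C; then sat. aq. NH4Cl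
Reagents that add atoms: diethylzinc, CC[Zn]CC
Why: Amino-alcohol-catalysed enantioselective addition of a dialkylzinc to an aryl aldehyde (Noyori-type ethylation), in which the zinc chelate of the (2S)-amino alcohol should deliver ethyl to the Si face of the aldehyde and so give the (S)-carbinol, as it does with benzaldehyde.

Step 2
Reactants: 2 (S)-1-(3,4,5-trimethoxyphenyl)propan-1-ol
Product: 3 (S)-1-(3,4,5-trimethoxyphenyl)propyl 2-bromoacetate
Conditions: BrCH2COBr (1.2 equiv), pyridine (1.5 equiv), CH2Cl2, −20 → 0 °C
Reagents that add atoms: bromoacetyl bromide, BrCC(Br)=O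
Why: O-acylation of a secondary alcohol by an acyl bromide with pyridine as acid scavenger; the C–O bond at the stereocentre is not broken, so the configuration is kept, and the base stops HBr from ionising the electron-rich benzylic position.

Step 3
Reactants: 3 (S)-1-(3,4,5-trimethoxyphenyl)propyl 2-bromoacetate; 4 diphenyl phosphite
Product: 5 (S)-1-(3,4,5-trimethoxyphenyl)propyl 2-(diphenoxyphosphoryl)acetate
Conditions: 4 (1.0 equiv), Et3N (1.3 equiv), CH2Cl2, 0 °C → rt
Reagents that add atoms: none
Why: Michaelis–Becker reaction, in which the phosphite anion formed with Et3N displaces the activated primary bromide by SN2 to make the P–C bond, the usual way to diaryl phosphonoacetates.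

Step 4
Reactants: 6 4-methoxybenzyl alcohol
Product: 7 4-methoxybenzyl methylthiomethyl ether
Conditions: NaH (1.1 equiv), NaI (cat.), ClCH2SMe (1.1 equiv), DME, 0 °C → rt
Reagents that add atoms: chloromethyl methyl sulfide, CSCCl
Why: Williamson etherification of the sodium alkoxide with an α-chloro sulfide under iodide catalysis should give the O,S-acetal cleanly.

Step 5
Reactants: 7 4-methoxybenzyl methylthiomethyl ether
Product: 8 4-methoxybenzyl chloromethyl ether
Conditions: SO2Cl2 (1.0 equiv), CH2Cl2, −78 °C; volatiles removed in vacuo, crude 8 used at once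
Reagents that add atoms: sulfuryl chloride, O=S(=O)(Cl)Cl
Why: S-chlorination of the O,S-acetal gives a chlorosulfonium ion that fragments to an oxocarbenium ion and MeSCl, and chloride capture gives the α-chloro ether (the standard conversion of methylthiomethyl ethers into chloromethyl ethers).

Step 6
Reactants: 5 (S)-1-(3,4,5-trimethoxyphenyl)propyl 2-(diphenoxyphosphoryl)acetate; 8 4-methoxybenzyl chloromethyl ether
Product: 9 (S)-1-(3,4,5-trimethoxyphenyl)propyl 2-(diphenoxyphosphoryl)-3-(4-methoxybenzyloxy)propanoate (both epimers at C2)
Conditions: NaH (1.05 equiv), THF, 0 °C; then 8 (1.3 equiv), −20 → 0 °C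
Reagents that add atoms: none
Why: C-alkylation of a phosphonoacetate carbanion by a highly reactive α-chloro ether, held at monoalkylation by the single equivalent of base and by the lower acidity and greater hindrance of the product; the new C2 centre needs no control because step 7 destroys it.

Step 7
Reactants: 9 (S)-1-(3,4,5-trimethoxyphenyl)propyl 2-(diphenoxyphosphoryl)-3-(4-methoxybenzyloxy)propanoate; 10 acetaldehyde
Product: 11 (S)-1-(3,4,5-trimethoxyphenyl)propyl (Z)-2-[(4-methoxybenzyloxy)methyl]but-2-enoate
Conditions: KOt-Bu (1.05 equiv), THF, −78 °C, 15 min; then MeCHO (3 equiv, freshly distilled), −78 → −20 °C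
Reagents that add atoms: none
Why: KOt-Bu removes the C2 proton of 9 (between P=O and the ester C=O), the carbanion adds to the acetaldehyde carbonyl, and the β-oxido phosphonate closes to an oxaphosphetane that expels potassium diphenyl phosphate to form the C2=C3 bond. The closest known reaction is the Z-selective Horner–Wadsworth–Emmons olefination of aldehydes with α-substituted diaryl phosphonoacetates (Ando variant), which gives (Z)-trisubstituted enoates. No ring is closed and no stereocentre is created; the C2 centre of 9 is destroyed, so both epimers converge, and the remote (S)-benzylic centre is not touched. The selectivity needed is the Z geometry (C3 methyl cis to the ester carbonyl): the electron-poor phenoxy groups on phosphorus make oxaphosphetane collapse faster than reversal of the addition, so the kinetically favoured adduct goes straight to the Z alkene, helped by the potassium counter-ion at −78 °C and the branched C2 substituent. The second selectivity, olefination over E1cB loss of 4-methoxybenzyloxide, rests on the poor leaving-group ability of an alkoxide from a doubly stabilised carbanion at −78 °C and on the excess of small, unhindered acetaldehyde.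

Step 8
Reactants: 11 (S)-1-(3,4,5-trimethoxyphenyl)propyl (Z)-2-[(4-methoxybenzyloxy)methyl]but-2-enoate
Product: 12 (S)-1-(3,4,5-trimethoxyphenyl)propyl (Z)-2-(hydroxymethyl)but-2-enoate
Conditions: DDQ (1.3 equiv), CH2Cl2/pH 7 phosphate buffer (10:1), 0 °C
Reagents that add atoms: none
Why: Oxidative cleavage of a 4-methoxybenzyl ether by DDQ (hydride abstraction from the 4-methoxybenzylic CH2, then hydrolysis of the oxocarbenium ion), selective because the trimethoxybenzylic C–H bears an acyloxy group that disfavours hydride loss, with the buffer preventing acid-induced ionisation of the benzylic ester.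

Step 9
Reactants: 12 (S)-1-(3,4,5-trimethoxyphenyl)propyl (Z)-2-(hydroxymethyl)but-2-enoate; 13 angelic acid
Product: 15 (S)-1-(3,4,5-trimethoxyphenyl)propyl (Z)-2-{[(Z)-2-methylbut-2-enoyl]oxymethyl}but-2-enoate, via angelic 2,4,6-trichlorobenzoic anhydride 14 (not isolated)
Conditions: 13 (3 equiv), 2,4,6-trichlorobenzoyl chloride (3 equiv), Et3N (3 equiv), toluene, rt, 2 h; then 12, toluene, 75 °C
Reagents that add atoms: 2,4,6-trichlorobenzoyl chloride, O=C(Cl)c1c(Cl)cc(Cl)cc1Cl (its atoms stay in 14 only, not in 15)
Why: Yamaguchi-type mixed-anhydride esterification run without DMAP, in which the primary alcohol attacks the unhindered angeloyl carbonyl of 14 and, with no nucleophilic catalyst adding reversibly to the β-carbon, the (Z)-2-methylbut-2-enoyl geometry should be kept.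

**Compound list**

1 | 3,4,5-trimethoxybenzaldehyde | COc1cc(C=O)cc(OC)c1OC | starting material
2 | (S)-1-(3,4,5-trimethoxyphenyl)propan-1-ol | O[C@@H](CC)c1cc(OC)c(OC)c(OC)c1 | intermediate
3 | (S)-1-(3,4,5-trimethoxyphenyl)propyl 2-bromoacetate | BrCC(=O)O[C@@H](CC)c1cc(OC)c(OC)c(OC)c1 | intermediate
4 | diphenyl phosphite | O=[PH](Oc1ccccc1)Oc1ccccc1 | starting material
5 | (S)-1-(3,4,5-trimethoxyphenyl)propyl 2-(diphenoxyphosphoryl)acetate | O=C(CP(=O)(Oc1ccccc1)Oc1ccccc1)O[C@@H](CC)c1cc(OC)c(OC)c(OC)c1 | intermediate
6 | 4-methoxybenzyl alcohol | COc1ccc(CO)cc1 | starting material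
7 | 4-methoxybenzyl methylthiomethyl ether | COc1ccc(COCSC)cc1 | intermediate
8 | 4-methoxybenzyl chloromethyl ether | COc1ccc(COCCl)cc1 | intermediate
9 | (S)-1-(3,4,5-trimethoxyphenyl)propyl 2-(diphenoxyphosphoryl)-3-(4-methoxybenzyloxy)propanoate, both epimers at C2 | COc1ccc(COCC(C(=O)O[C@@H](CC)c2cc(OC)c(OC)c(OC)c2)P(=O)(Oc2ccccc2)Oc2ccccc2)cc1 | intermediate
10 | acetaldehyde | CC=O | starting material
11 | (S)-1-(3,4,5-trimethoxyphenyl)propyl (Z)-2-[(4-methoxybenzyloxy)methyl]but-2-enoate | COc1ccc(COC/C(=C/C)C(=O)O[C@@H](CC)c2cc(OC)c(OC)c(OC)c2)cc1 | intermediate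
12 | (S)-1-(3,4,5-trimethoxyphenyl)propyl (Z)-2-(hydroxymethyl)but-2-enoate | OC/C(=C/C)C(=O)O[C@@H](CC)c1cc(OC)c(OC)c(OC)c1 | intermediate
13 | angelic acid, (Z)-2-methylbut-2-enoic acid | C/C=C(/C)C(=O)O | starting material
14 | angelic 2,4,6-trichlorobenzoic anhydride | C/C=C(/C)C(=O)OC(=O)c1c(Cl)cc(Cl)cc1Cl | intermediate
15 | (S)-1-(3,4,5-trimethoxyphenyl)propyl (Z)-2-{[(Z)-2-methylbut-2-enoyl]oxymethyl}but-2-enoate (CNP0198521.1) | C/C=C(/C)C(=O)OC/C(=C/C)C(=O)O[C@@H](CC)c1cc(OC)c(OC)c(OC)c1 | target

**Step count**

Total: 9 steps. Longest linear sequence: 7 steps (steps 1, 2, 3, 6, 7, 8, 9); the side branch to the chloromethyl ether is 2 steps (steps 4, 5).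

**Steps most likely to fail**

Step 7 (key step). The Z-selectivity may erode with so small an aldehyde. The carbanion may also lose 4-methoxybenzyloxide by β-elimination before it meets the aldehyde, or acetaldehyde may self-condense under the base. The fallback sets out from alcohol 2 and builds the alkene by syn-hydroalumination instead of olefination. Alcohol 2 is esterified with but-2-ynoic acid (DCC, cat. DMAP, CH2Cl2, −20 → 0 °C) to give (S)-1-(3,4,5-trimethoxyphenyl)propyl but-2-ynoate F1. Conjugate syn-hydroalumination of the ynoate with i-Bu2AlH and N-methylmorpholine N-oxide in THF at 0 °C places hydrogen on C3 and aluminium on C2 on the same side. Trapping of this α-aluminated enoate with monomeric formaldehyde with retention (the vinylalumination route to Z-configured Morita–Baylis–Hillman-type adducts) should put the C3 methyl cis to the ester. The route is rejoined at alcohol 12, with no protecting group needed.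

Step 6. The labile α-chloro ether may hydrolyse or self-condense before it alkylates, and the phosphonoacetate anion may be O-alkylated or alkylated twice. The fallback sets out from phosphonoacetate 5 and forms the C2–CH2 bond by condensation and the CH2–O bond by conjugate addition. Compound 5 is condensed with paraformaldehyde under piperidinium acetate catalysis in toluene in the presence of excess 4-methoxybenzyl alcohol 6. The Knoevenagel product, (S)-1-(3,4,5-trimethoxyphenyl)propyl 2-(diphenoxyphosphoryl)prop-2-enoate F2, takes up the alcohol by oxa-Michael addition (promoted separately by catalytic PBu3 if needed), as methanol does in the classical preparation of 3-methoxy-2-phosphonopropanoates. The route is rejoined at phosphonate 9.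

Step 9. The angeloyl group may isomerise to the tigloyl (E) group while the carboxyl is activated, or acylation by the hindered mixed anhydride may be too slow. The fallback sets out from alcohol 12 and activates the alcohol instead of the acid: Mitsunobu esterification of 12 with angelic acid 13 (PPh3, DIAD, THF, 0 °C). The angelate then acts only as a nucleophile and its geometry is not at risk. The route is rejoined at target 15; this fallback makes no new compound (F0).

**Further compounds**

F1 | step 7 | (S)-1-(3,4,5-trimethoxyphenyl)propyl but-2-ynoate | CC#CC(=O)O[C@@H](CC)c1cc(OC)c(OC)c(OC)c1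
F2 | step 6 | (S)-1-(3,4,5-trimethoxyphenyl)propyl 2-(diphenoxyphosphoryl)prop-2-enoate | C=C(C(=O)O[C@@H](CC)c1cc(OC)c(OC)c(OC)c1)P(=O)(Oc1ccccc1)Oc1ccccc1
F0 | step 9 | none | none
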